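The route closes ring D (C8–C15–C16–C13–C14) last, across the 1,3-related carbons C8 and C13 of a preformed cyclohexene ring C. A 2-bromoallyl arm on the quaternary C8 is converted into a C16 vinyl radical that attacks the C12=C13 alkene in 5-exo fashion, giving the bicyclo[3.2.1]octane, the C13 stereocentre and the exocyclic C16=C17 alkene needed for the diol in one operation. The precursor is an open ring A–ring C diester: ring C comes from a desymmetrised tetrahydrophthalic half-ester, and ring A is annulated onto its carboxyl carbon (C10) by aldol condensation and conjugate methylation.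

Key step: step 9

Remark: atom labels follow ent-kaurane numbering (ring A = C1–C5, C10; ring C = C8, C9, C11–C14; ring D = C8, C14, C13, C16, C15; C6 and C7 = formyl carbons; C17 = hydroxymethyl; C18, C20 = methyls; C19 = carboxyl).
Remark: half-ester 1 is taken as purchased in enantiopure form (it is also the product of cinchona-alkaloid-mediated methanolysis of cis-1,2,3,6-tetrahydrophthalic anhydride).
Remark: C5 is carried as an unassigned (epimeric) centre from compound 10 to compound 22 and is written without configuration in their SMILES; it is set in step 14.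
Remark: the target is taken as the open dialdehyde acid as drawn; its ring–chain tautomer (cis-fused lactol between the C19 acid and the C6 aldehyde) is expected to be in equilibrium with it.

Step 1
Reactants: 1 (1S,2R)-2-(methoxycarbonyl)cyclohex-4-ene-1-carboxylic acid; 2 2-(3-chloropropyl)-2-methyl-1,3-dioxolane
Product: 5 cis keto ester ketal, via acid chloride 3 (not isolated), via Grignard reagent 4 (not isolated)
Conditions: 1, (COCl)2, DMF (cat.), CH2Cl2, 0 to 23 °C; separately 2, Mg, THF, 50 °C; then Fe(acac)3 (3 mol %), THF, −78 °C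
Reagents that add atoms: none
Why: Iron-catalysed acylation of the Grignard reagent by the acid chloride should stop at the ketone at low temperature and spare the methyl ester (Grignard acylation); C8, alpha to the ester, is not enolised, and any erosion at C9 is irrelevant because C9 is equilibrated in step 2.

Step 2
Reactants: 5 cis keto ester ketal
Product: 7 trans enone, via diketone 6 (not isolated)
Conditions: 1 M HCl, THF, 23 °C; then TsOH·H2O (cat.), toluene, reflux (Dean–Stark)
Reagents that add atoms: water, O
Why: Ketal hydrolysis gives the 1,5-diketone, whose intramolecular aldol condensation (C5 onto the C10 carbonyl) can dehydrate only to the 3-substituted cyclohexenone (ring A closed), while acid-mediated enolisation toward C9 should equilibrate C9 to the trans, diequatorial arrangement relative to the untouched C8 ester centre; any minor cis isomer is removed by chromatography.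

Step 3
Reactants: 7 trans enone
Product: 9 triethylsilyl enol ether, via aluminium enolate 8 (not isolated)
Conditions: Me3Al, Cu(O2CC4H3S) (2 mol %), chiral phosphoramidite ligand (4 mol %), Et2O, −30 °C; then Et3SiOTf, −78 to 0 °C
Reagents that add atoms: trimethylaluminium, C[Al](C)C; triethylsilyl trifluoromethanesulfonate, CC[Si](CC)(CC)OS(=O)(=O)C(F)(F)F
Why: Copper-catalysed asymmetric conjugate addition of Me3Al to the 3-substituted cyclohexenone should create the quaternary C10 under ligand control (ligand enantiomer chosen for 10S and expected to reinforce the bias of the C9 centre), and silylation of the aluminium enolate fixes the C4=C5 enolate regiochemistry.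

Step 4
Reactants: 9 triethylsilyl enol ether
Product: 10 beta-keto dimethyl acetal (C5 epimers)
Conditions: HC(OMe)3, Me3SiOTf (cat.), CH2Cl2, −78 °C
Reagents that add atoms: trimethyl orthoformate, COC(OC)OC
Why: Mukaiyama-type addition of the silyl enol ether to the dimethoxycarbenium ion from the orthoformate should place C6 on C5 regiospecifically at the aldehyde oxidation level; the epimerisable C5 centre is deliberately left uncontrolled here and is set in step 14.

Step 5
Reactants: 10 beta-keto dimethyl acetal
Product: 12 enol triflate, via potassium enolate 11 (not isolated)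
Conditions: KN(SiMe3)2, THF, −78 °C; then PhNTf2, −78 to 0 °C
Reagents that add atoms: N-phenylbis(trifluoromethanesulfonimide), O=S(=O)(N(c1ccccc1)S(=O)(=O)C(F)(F)F)C(F)(F)F
Why: Kinetic deprotonation of the ketone should occur at the unhindered C3 methylene, not at the tertiary C5 flanked by the quaternary C10 nor at the much less acidic ester alpha-position C8, and O-triflation then gives the C3=C4 enol triflate (enol triflate formation).

Step 6
Reactants: 12 enol triflate
Product: 13 enoate (2-(trimethylsilyl)ethyl ester at C19)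
Conditions: Pd(OAc)2 (5 mol %), PPh3 (10 mol %), CO (1 atm), Me3SiCH2CH2OH, Et3N, DMF, 60 °C
Reagents that add atoms: carbon monoxide, [C-]#[O+]; 2-(trimethylsilyl)ethanol, C[Si](C)(C)CCO
Why: Palladium-catalysed alkoxycarbonylation of the enol triflate (oxidative addition, CO insertion, alcoholysis) should introduce C19 as a fluoride-labile ester that can later be told apart from the C7 methyl ester.

Step 7
Reactants: 13 enoate
Product: 15 C4-methylated diester, via lithium enolate 14 (not isolated)
Conditions: Li[HB(sec-Bu)3], THF, −78 °C; then MeI, DMPU, −78 to 0 °C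
Reagents that add atoms: iodomethane, CI
Why: Conjugate hydride delivery to the unhindered beta-carbon C3 gives the C4 ester enolate, which should be methylated from the equatorial face opposite the syn-axial C10 methyl (reductive alkylation), so that C18 ends equatorial and the C19 ester axial and cis to C20; the saturated C7 ester is not reduced at −78 °C.

Step 8
Reactants: 15 C4-methylated diester
Product: 17 C8 2-bromoallyl diester, via lithium enolate 16 (not isolated)
Conditions: LiN(CHMe2)2, THF–DMPU, −78 °C; then 2,3-dibromopropene, −78 to −20 °C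
Reagents that add atoms: 2,3-dibromopropene, C=C(Br)CBr
Why: C8–H is the only remaining acidic C–H, and alkylation of its ester enolate by the allylic bromide should occur anti to the bulky ring A substituent on C9 (held axial by allylic strain in the exocyclic enolate), making C8 quaternary with the arm C15–C16(Br)=C17 trans to C10 (enolate alkylation).

Step 9
Reactants: 17 C8 2-bromoallyl diester
Product: 18 bicyclo[3.2.1]octane with exocyclic C16=C17
Conditions: Bu3SnH (0.05 M), AIBN (cat.), benzene, 80 °C
Reagents that add atoms: none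
Why: Bromine abstraction by the tributyltin radical gives a sigma vinyl radical at C16 that adds to C13 of the C12=C13 alkene, and the secondary C12 radical is then quenched by Bu3SnH, so the C13–C16 bond, ring D and the exocyclic C16=C17 alkene arise in one operation. The closest known reaction type is the tin-hydride-mediated 5-exo-trig cyclisation of 2-bromoallyl groups onto cycloalkenes, an established entry to bicyclo[3.2.1]octanes. Ring D (C8, C15, C16, C13, C14) closes in the 5-exo-trig mode. The new stereocentre C13 is dictated by the quaternary C8, because the two-atom tether C15–C16 can bridge C8 and C13 only on the face of ring C that carries the axial arm. The step needs 5-exo attack at C13 and not 6-endo attack at C12 (bicyclo[2.2.2]octane), and no homoallyl rearrangement of the C12 radical; the intrinsic 5-exo preference of vinyl radicals and a tin hydride concentration high enough to trap the C12 radical promptly should secure both.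

Step 10
Reactants: 18 bicyclo[3.2.1]octane diester
Product: 19 C19 acid
Conditions: Bu4NF, THF, 23 °C; aq. NH4Cl
Reagents that add atoms: none
Why: Fluoride attack at silicon triggers beta-elimination of ethene and Me3SiF (silyl-ethyl ester cleavage), which should free the hindered C19 acid without touching the methyl ester, the acetal or the alkene.

Step 11
Reactants: 19 C19 acid
Product: 20 C7 primary alcohol
Conditions: LiEt3BH, THF, 0 to 23 °C; then H2O
Reagents that add atoms: none
Why: LiEt3BH first converts the acid into the unreactive carboxylate and should then reduce the hindered neopentyl methyl ester at C7 to the primary alcohol (hydride reduction of an ester).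

Step 12
Reactants: 20 C7 primary alcohol
Product: 21 C7 aldehyde
Conditions: Dess–Martin periodinane, NaHCO3, CH2Cl2, 23 °C
Reagents that add atoms: none
Why: Dess–Martin oxidation should convert the neopentyl alcohol into the non-enolisable C7 aldehyde under buffered conditions that tolerate the free acid, the acetal and the alkene.

Step 13
Reactants: 21 C7 aldehyde
Product: 22 16,17-diol
Conditions: OsO4 (2 mol %), N-methylmorpholine N-oxide, citric acid, Me3COH–H2O, 23 °C
Reagents that add atoms: N-methylmorpholine N-oxide, C[N+]1([O-])CCOCC1; water, O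
Why: Catalytic OsO4 dihydroxylation of the 1,1-disubstituted exocyclic alkene should occur on the exo face of the two-carbon bridge (syn to the C14 bridge, away from the C9–C11–C12 bridge), which places the C16 hydroxyl exo and C17 endo as required.

Step 14
Reactants: 22 16,17-diol
Product: 24 target acid, via 5-epi dial acid 23 (not isolated)
Conditions: 1 M HCl, THF–H2O, 23 °C; then pyrrolidine (cat.), AcOH, THF–H2O, 23 °C
Reagents that add atoms: water, O
Why: Aqueous acid unmasks the C6 aldehyde (acetal hydrolysis), and the only enolisable centre, C5, is then equilibrated through the amine-catalysed enamine, the epimer with C6 cis to the C19 acid being withdrawn as its cis-fused five-membered lactol (ring–chain tautomer of the target), which the trans-diaxial 5-epimer cannot form.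

Compound list
1 | (1S,2R)-2-(methoxycarbonyl)cyclohex-4-ene-1-carboxylic acid (cis half-ester; acid-bearing carbon = C9, ester-bearing carbon = C8) | OC(=O)[C@H]1CC=CC[C@H]1C(=O)OC | starting material
2 | 2-(3-chloropropyl)-2-methyl-1,3-dioxolane | CC1(CCCCl)OCCO1 | starting material
3 | methyl (1R,6S)-6-(chlorocarbonyl)cyclohex-3-ene-1-carboxylate | ClC(=O)[C@H]1CC=CC[C@H]1C(=O)OC | intermediate
4 | [3-(2-methyl-1,3-dioxolan-2-yl)propyl]magnesium chloride | CC1(CCC[Mg]Cl)OCCO1 | intermediate
5 | methyl (1R,6S)-6-[4-(2-methyl-1,3-dioxolan-2-yl)butanoyl]cyclohex-3-ene-1-carboxylate (cis) | CC1(CCCC(=O)[C@H]2CC=CC[C@H]2C(=O)OC)OCCO1 | intermediate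
6 | methyl (1R,6S)-6-(5-oxohexanoyl)cyclohex-3-ene-1-carboxylate (cis 1,5-diketone as first formed) | CC(=O)CCCC(=O)[C@H]1CC=CC[C@H]1C(=O)OC | intermediate
7 | methyl (1R,6R)-6-(3-oxocyclohex-1-en-1-yl)cyclohex-3-ene-1-carboxylate (trans; 8R,9R) | O=C1C=C(CCC1)[C@@H]2CC=CC[C@H]2C(=O)OC | intermediate
8 | dimethylaluminium C4=C5 enolate of the 10-methyl ketone (8R,9R,10S) | C[C@@]1([C@@H]2CC=CC[C@H]2C(=O)OC)CCCC(O[Al](C)C)=C1 | intermediate
9 | methyl (1R,6R)-6-[(1S)-1-methyl-3-(triethylsilyloxy)cyclohex-2-en-1-yl]cyclohex-3-ene-1-carboxylate | C[C@@]1([C@@H]2CC=CC[C@H]2C(=O)OC)CCCC(O[Si](CC)(CC)CC)=C1 | intermediate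
10 | methyl (1R,6R)-6-[(1S)-2-(dimethoxymethyl)-1-methyl-3-oxocyclohexyl]cyclohex-3-ene-1-carboxylate (C5 epimers) | C[C@@]1([C@@H]2CC=CC[C@H]2C(=O)OC)CCCC(=O)C1C(OC)OC | intermediate
11 | potassium C3=C4 enolate of 10 | C[C@@]1([C@@H]2CC=CC[C@H]2C(=O)OC)CCC=C([O-])C1C(OC)OC.[K+] | intermediate
12 | methyl (1R,6R)-6-[(1S)-2-(dimethoxymethyl)-1-methyl-3-(trifluoromethylsulfonyloxy)cyclohex-3-en-1-yl]cyclohex-3-ene-1-carboxylate (C5 epimers) | C[C@@]1([C@@H]2CC=CC[C@H]2C(=O)OC)CCC=C(OS(=O)(=O)C(F)(F)F)C1C(OC)OC | intermediate
13 | 2-(trimethylsilyl)ethyl (5S)-6-(dimethoxymethyl)-5-[(1R,6R)-6-(methoxycarbonyl)cyclohex-3-en-1-yl]-5-methylcyclohex-1-ene-1-carboxylate (C5 epimers) | C[C@@]1([C@@H]2CC=CC[C@H]2C(=O)OC)CCC=C(C(=O)OCC[Si](C)(C)C)C1C(OC)OC | intermediate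
14 | lithium C4 ester enolate formed by hydride addition to 13 | C[C@@]1([C@@H]2CC=CC[C@H]2C(=O)OC)CCCC(=C([O-])OCC[Si](C)(C)C)C1C(OC)OC.[Li+] | intermediate
15 | 2-(trimethylsilyl)ethyl (1R,3S)-2-(dimethoxymethyl)-3-[(1R,6R)-6-(methoxycarbonyl)cyclohex-3-en-1-yl]-1,3-dimethylcyclohexane-1-carboxylate (4R,8R,9R,10S; C5 epimers) | C[C@@]1([C@@H]2CC=CC[C@H]2C(=O)OC)CCC[C@@](C)(C(=O)OCC[Si](C)(C)C)C1C(OC)OC | intermediate
16 | lithium C8 ester enolate of 15 | C[C@@]1([C@@H]2CC=CCC2=C([O-])OC)CCC[C@@](C)(C(=O)OCC[Si](C)(C)C)C1C(OC)OC.[Li+] | intermediate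
17 | 2-(trimethylsilyl)ethyl (1R,3S)-3-[(1S,6R)-6-(2-bromoprop-2-en-1-yl)-6-(methoxycarbonyl)cyclohex-3-en-1-yl]-2-(dimethoxymethyl)-1,3-dimethylcyclohexane-1-carboxylate (4R,8R,9S,10S; the C9 descriptor changes by priority only; arm trans to C10) | C[C@@]1([C@@H]2CC=CC[C@@]2(C(=O)OC)CC(Br)=C)CCC[C@@](C)(C(=O)OCC[Si](C)(C)C)C1C(OC)OC | intermediate
18 | methyl (1R,2S,5R)-2-[(1S,3R)-2-(dimethoxymethyl)-1,3-dimethyl-3-{[2-(trimethylsilyl)ethoxy]carbonyl}cyclohexyl]-6-methylidenebicyclo[3.2.1]octane-1-carboxylate (4R,8R,9S,10S,13R) | C[C@@]1([C@@H]2CC[C@@H]3C[C@@]2(C(=O)OC)CC3=C)CCC[C@@](C)(C(=O)OCC[Si](C)(C)C)C1C(OC)OC | intermediate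
19 | (1R,3S)-2-(dimethoxymethyl)-3-[(1R,2S,5R)-1-(methoxycarbonyl)-6-methylidenebicyclo[3.2.1]octan-2-yl]-1,3-dimethylcyclohexane-1-carboxylic acid | C[C@@]1([C@@H]2CC[C@@H]3C[C@@]2(C(=O)OC)CC3=C)CCC[C@@](C)(C(=O)O)C1C(OC)OC | intermediate
20 | (1R,3S)-2-(dimethoxymethyl)-3-[(1R,2S,5R)-1-(hydroxymethyl)-6-methylidenebicyclo[3.2.1]octan-2-yl]-1,3-dimethylcyclohexane-1-carboxylic acid | C[C@@]1([C@@H]2CC[C@@H]3C[C@@]2(CO)CC3=C)CCC[C@@](C)(C(=O)O)C1C(OC)OC | intermediate
21 | (1R,3S)-2-(dimethoxymethyl)-3-[(1R,2S,5R)-1-formyl-6-methylidenebicyclo[3.2.1]octan-2-yl]-1,3-dimethylcyclohexane-1-carboxylic acid | C[C@@]1([C@@H]2CC[C@@H]3C[C@@]2(C=O)CC3=C)CCC[C@@](C)(C(=O)O)C1C(OC)OC | intermediate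
22 | (1R,3S)-2-(dimethoxymethyl)-3-[(1R,2S,5R,6R)-1-formyl-6-hydroxy-6-(hydroxymethyl)bicyclo[3.2.1]octan-2-yl]-1,3-dimethylcyclohexane-1-carboxylic acid (16-OH exo) | C[C@@]1([C@@H]2CC[C@@H]3C[C@@]2(C=O)C[C@]3(O)CO)CCC[C@@](C)(C(=O)O)C1C(OC)OC | intermediate
23 | 5-epimer of the target, (1R,2R,3S)-2-formyl-3-[(1R,2S,5R,6R)-1-formyl-6-hydroxy-6-(hydroxymethyl)bicyclo[3.2.1]octan-2-yl]-1,3-dimethylcyclohexane-1-carboxylic acid | C[C@@]1([C@@H]2CC[C@@H]3C[C@@]2(C=O)C[C@]3(O)CO)CCC[C@@](C)(C(=O)O)[C@@H]1C=O | intermediate
24 | CNP0159160.1, (1R,2S,3S)-2-formyl-3-[(1R,2S,5R,6R)-1-formyl-6-hydroxy-6-(hydroxymethyl)bicyclo[3.2.1]octan-2-yl]-1,3-dimethylcyclohexane-1-carboxylic acid (4R,5S,8R,9S,10S,13R,16R) | C[C@@]1([C@@H]2CC[C@@H]3C[C@@]2(C=O)C[C@]3(O)CO)CCC[C@@](C)(C(=O)O)[C@H]1C=O | target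

Total step count: 14.
Longest linear sequence: 14 steps (1 to 24); the Grignard reagent from 2 is made and used within step 1.

Steps most likely to fail

Step 3. The conjugate methylation may be sluggish at the hindered beta-carbon, or may show poor facial selectivity at C10 if ligand control and the C9 stereocentre are mismatched. The fallback sets out from 7 and returns at 9, and replaces reagent-controlled addition by intramolecular delivery. Corey–Bakshi–Shibata reduction (oxazaborolidine catalyst, BH3·SMe2, THF, −20 °C) gives the allylic alcohol F1. Hydroxyl-directed Simmons–Smith cyclopropanation (Et2Zn, CH2I2, CH2Cl2, 0 °C) adds the methylene cis to the carbinol and gives the cyclopropyl carbinol F2. Dess–Martin oxidation gives the cyclopropyl ketone F3. Dissolving-metal cleavage of the exocyclic cyclopropane bond that overlaps with the carbonyl (Li, NH3, THF, −78 °C) unveils the C10 methyl and the C4=C5 lithium enolate, which is trapped with Et3SiCl and Et3N to give 9.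

Step 7. Hydride delivery may be incomplete, or proton transfer from C8–H to the C4 enolate may lead to methylation at the wrong ester alpha-carbon. The fallback sets out from 13 and returns at 15, and removes the competing acidic site before a dissolving-metal reductive alkylation. Me3SnOH (ClCH2CH2Cl, 80 °C) cleaves only the methyl ester and gives the C7 acid F4. With the carboxylate as a non-enolisable, non-reducible spectator, Li in NH3 and THF with Me3COH (1 equiv) at −78 °C followed by MeI gives the C4-methylated acid F5. Me3SiCHN2 in MeOH–toluene re-forms the methyl ester, giving 15.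

Step 14. Equilibration at the hindered C5 may be incomplete, the equilibrium may not favour the lactol-forming epimer, or the acid may damage the tertiary 16-ol. The fallback sets out from 10 and returns at 24, and fixes C5 early. Base equilibration of 10 (NaOMe cat., MeOH, 0 °C) and chromatographic separation give the single C5 epimer F6 with C6 trans to the C9 substituent; the other epimer is recycled through the same equilibration. F6 is carried through steps 5 to 13 with the same reagents, as the C5-defined members of 12 to 22, since C5 can no longer enolise once the C4 ketone is converted. The final acetal hydrolysis is then run without the amine buffer (1 M HCl, THF, 0 °C) to give 24.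

Further compounds
F1 | step 3 | methyl (1R,6R)-6-[(3R)-3-hydroxycyclohex-1-en-1-yl]cyclohex-3-ene-1-carboxylate (allylic alcohol) | O[C@H]1C=C([C@@H]2CC=CC[C@H]2C(=O)OC)CCC1
F2 | step 3 | cyclopropyl carbinol: bicyclo[4.1.0]heptan-2-ol bearing the ring C unit at C6 (= C10), cyclopropane methylene cis to the hydroxyl | C3[C@@]1([C@@H]2CC=CC[C@H]2C(=O)OC)CCC[C@@H](O)[C@H]13
F3 | step 3 | cyclopropyl ketone: the bicyclo[4.1.0]heptan-2-one from F2 | C3[C@@]1([C@@H]2CC=CC[C@H]2C(=O)OC)CCCC(=O)[C@H]13
F4 | step 7 | C7 carboxylic acid corresponding to enoate 13 (C5 epimers) | C[C@@]1([C@@H]2CC=CC[C@H]2C(=O)O)CCC=C(C(=O)OCC[Si](C)(C)C)C1C(OC)OC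
F5 | step 7 | C7 carboxylic acid corresponding to 15 (C4 methylated; C5 epimers) | C[C@@]1([C@@H]2CC=CC[C@H]2C(=O)O)CCC[C@@](C)(C(=O)OCC[Si](C)(C)C)C1C(OC)OC
F6 | step 14 | single C5 epimer of 10, methyl (1R,6R)-6-[(1S,2R)-2-(dimethoxymethyl)-1-methyl-3-oxocyclohexyl]cyclohex-3-ene-1-carboxylate | C[C@@]1([C@@H]2CC=CC[C@H]2C(=O)OC)CCCC(=O)[C@H]1C(OC)OC
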